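All runs are simulated with made-up constants; scatter was added.

1. 3 amounts of target are asked of the flask, which is charged more concentrated than the two earlier runs I have to reason from.

| setting | north-east | south | flask |
|---|---|---|---|
| starting material | 0.050 M | 0.075 M | 0.10 M |
| partner | 1.1 equiv | 1.1 equiv | 1.10 equiv |
| remark | run made earlier | run made earlier |  |
| time |  |  | 1.0 h |

| run | time / min | target / % | starting material / % |
|---|---|---|---|
| north-east | 20.0 | 6.7 | 82.4 |
| north-east | 40.0 | 9.7 | 66.6 |
| north-east | 50.0 | 10.8 | 60.7 |
| north-east | 80.0 | 10.7 | 45.1 |
| south | 6.00 | 1.9 | 94.5 |
| south | 12.0 | 3.9 | 88.8 |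
| south | 30.0 | 9.1 | 74.1 |
| south | 80.0 | 9.5 | 44.0 |

(readings scatter by 0.5 percentage points)

1. amount of target in percent of the starting material charged, at 3.0 min, 15 min and 1.0 h



2. The north-east run looks contradictory: from 50.0 min to 80.0 min it loses 16 percentage points of starting material, yet target reads 10.8 % and then 10.7 %.

3. I divide the rate of gain of target by the rate of loss of starting material, so that time drops out: the first north-east reading gives 0.381 for this yield ratio, target gained per starting material lost, the field's selectivity. Over the last north-east interval the same ratio reads −0.00641, zero within the scatter, so I read the starting material as still leaving while its loss no longer yields target.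

4. The first north-east reading gives a first-order loss of starting material of 0.00968 min⁻¹, and if the flask keeps that rate and the yield ratio up to 15 min, my own estimate of target there is 5.14 %. At 80.0 min target reads 10.7 % in the north-east run and 9.5 % in the south run, lower at the larger charge, so I expect the flask at 1.0 h to stand below the south reading, though I commit to no firm figure for it.

5. The forecast says 1.05 %, 4.8 % and 7.5 %, reasoning “as if something limited in absolute concentration runs out”, and its value at 15 min lies below my estimate.

6. The flask gives 0.924 %, 5.83 % and 8.92 %, so the forecast stands within the tolerance.

    partner → second intermediate (k = 0.00864 s⁻¹)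
    open intermediate + second intermediate → target (k = 0.120 L mol⁻¹ s⁻¹)
    starting material → open intermediate (k = 1.64 × 10⁻⁴ s⁻¹)
    2 second intermediate → homo product (k = 0.114 L mol⁻¹ s⁻¹)
    starting material + target → side product (k = 4.26 × 10⁻⁴ L mol⁻¹ s⁻¹)

7. By 1.00 h the flask's yield ratio is 0.197, below the 0.381 read early, and it holds 0.0502 M of homo product. A second flask run without the path to homo product gives 40.7 % of target instead of 8.92 %, so the forecast's 7.5 % would fail there. Against the 44.4 % of starting material that the first flask turns over to open intermediate, that is a ratio of 0.917.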